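## The problem

Bisoflavolin I (14) is made of two isoflavone (3-aryl-4H-chromen-4-one) units joined by one diaryl ether oxygen. The oxygen runs from C4' of ring B of the 8-chloro-5,7-dihydroxy unit (unit 1) to C8 of ring A of a genistein-type unit (unit 2). The molecule has no stereocentre, so no centre can control another, and every difficulty is one of position. Each ring A is a pentasubstituted benzene in which the C8 substituent (chlorine in unit 1, the aryloxy group in unit 2) must sit beside the pyranone oxygen O1 and not beside the C5 oxygen. The 6-substituted isomers are what an unselective chlorination or an unselective closure onto a phloroglucinol-type ketone would also give, and hot acid or base can interconvert the two series by opening and re-closing the pyranone. Five phenols on resorcinol-type rings are oxidisable and must stay masked to the last step, C2 of an isoflavone is open to nucleophiles (base removes it as formate), and the aryl chloride rules out hydrogenolysis and therefore benzyl ethers. The feature that the plan exploits is that an acylated 1-X-2,4-dimethoxybenzene (X = Cl or aryloxy) has its carbonyl-bearing carbon, the future C4a, between a methoxy carbon (the future C5) and a single C–H (the future C8a), and this C–H lies next to the carbon bearing X (the future C8). A ketone-directed C–H oxygenation therefore has one place to go in each unit, and it is the right one for O1.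

## Retrosynthesis

**O–CH3 bonds.** The five O–H groups of 14 are traced back to the pentamethyl ether 13, to be cleaved in one operation with BBr3. Methyl is preferred to benzyl, silyl or acetal protection because it passes through Lewis-acid acylations and an oxidising CF3CO2H medium and needs no hydrogenolysis beside a C–Cl bond. The cleavage is placed after ring closure on purpose: while C5–O is a methyl ether, each ketone has only one free ortho oxygen, so the pyranone cannot close toward the wrong side. 13 is no simpler in skeleton, but it is robust and non-phenolic. The forward step must leave the diaryl ether and the chloride alone, which have no sp3 carbon for bromide to attack.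

**Pyranone rings.** In 13, O1–C2 and C2–C3 are cut in both units, which leads to the bis(2-hydroxydeoxybenzoin) 11. C2 is returned by N,N-dimethylformamide dimethyl acetal by way of the bis-enaminone 12. The neighbouring cut, C3–C1' (coupling of a 3-halochromone or an aryl shift), would keep the chromone nucleus and with it the O1 problem. The deoxybenzoin cut removes two rings at once and leaves a bis-ketone whose carbon framework is open to Friedel–Crafts chemistry. The forward reaction needs a free phenol ortho to each ketone and an unhindered CH2, and 11 has both.

**The two ring oxygens (key disconnection).** Both C8a–O1 bonds of 11 are cut back to C–H, which gives the bis-deoxybenzoin 9; in the forward direction the bis(trifluoroacetate) 10 lies between them. Positional certainty speaks for this cut. If O1 came in with the arene (a phloroglucinol ether), each ketone would have two ortho oxygens to tell apart and chlorine would have to be placed among three activated positions. In 9 chlorine is bought in place and each ketone has a single ortho hydrogen. The simplification is large, since every ring of 9 is a commercial substitution pattern. The forward step must deliver two chelate-directed oxygenations at C–H bonds that are flanked by a second substituent, in the presence of alkoxy-bearing rings and two benzylic methylenes.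

**Unit 1 ketone.** The C4–C4a bond of unit 1 in 9 is cut to 1-chloro-2,4-dimethoxybenzene 7 and the acid chloride 8, made in the flask from the keto acid 6. This bond is formed last because an acid chloride must not carry a ring more nucleophilic than the arene it is to acylate. In 8 the trioxygenated ring already bears its acyl group. In 7 the site para to one methoxy group and ortho to the other is the only strongly activated, unhindered one. The forward reaction needs a Lewis acid mild enough (SnCl4) to spare the methyl ethers ortho to the ketones, since those ethers are the lock for the later ring closure.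

**Unit 2 ketone.** 6 is the acid of the methyl ester 5; the ester shields the carboxyl group during the first acylation. In 5 the C4–C4a bond of unit 2 is cut to the diaryl ether 3 and commercial 2-(4-methoxyphenyl)acetyl chloride 4. The ring to be acylated in 3 carries three oxygens. Its C5 (para to the 2-methoxy and ortho to the 4-methoxy group) is far more reactive than the shielded position between the methoxy groups, than C6 (meta to both), and than the mono-oxygenated rings. The acyl group therefore enters so that its one ortho hydrogen is the one next to the ether carbon, as the key step requires.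

**Diaryl ether.** 3 is cut at the O–C4' bond into 2,4-dimethoxyphenol 1 and methyl 2-(4-bromophenyl)acetate 2, to be joined by copper-catalysed O-arylation. Forming this bond first means the phenol has only one ortho substituent; in the target the same oxygen sits between two substituted carbons. An uncatalysed SNAr on 4-fluoroacetophenone would be more certain but needs three further steps to turn acetyl into CH2CO2CH3. The coupling with 2 gives the arylacetic ester in one step.

## Roads not taken

**Alternative 1:** The cut goes through ring B of unit 1. The para-phenylene ring that carries the ether oxygen is taken apart into methyl coumalate A3 as the diene and the aryl ethynyl ether A2 (1-benzyloxy-2-ethynyloxy-3,5-dimethoxybenzene). In the forward key step A2 adds across C3 and C6 of A3, the bicyclic adduct loses CO2, and the benzoate A1 (methyl 4-(2-benzyloxy-4,6-dimethoxyphenoxy)benzoate) results.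
- Merits: the hindered aryl–O bond at a doubly ortho-oxygenated carbon is present from the start and needs no copper coupling. The O1 oxygen of unit 2 arrives as a benzyl ether, so that unit needs no C–H oxidation. The cycloaddition is reliably para-selective.
- Weak points: the ring that is built is the one ring of 14 that can be bought with the right pattern (as in 2). A1 is a benzoate, one carbon short of the arylacetic acid, so a homologation sequence follows. A2 is a sensitive ynol ether that must itself be prepared. In the ring derived from A1 the two open positions are each flanked by two alkoxy groups and nearly equal in reactivity, so the later acylation loses positional certainty. The benzyl ether must later be removed in a molecule that holds an aryl chloride. Unit 1 still needs its own solution for O1.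
- Comparison: this road is better in that the unit 2 oxygen never depends on a C–H oxidation. The chosen plan sets against it seven steps instead of well over ten, acylation positions that are not in doubt, and one operation for both ring oxygens.

**Alternative 2:** The cut is the C3–C1' bond of both units, traced back to the bis-flavanone A5 in which each aryl group still sits on C2. In the forward key step Tl(O3SC6H4CH3)3 (trivalent thallium) or PhI(OH)OTs (trivalent iodine) attacks each enolised chromanone at C3, the para-oxygenated aryl group shifts from C2 to C3, and loss of a proton gives the pentamethyl ether A4, which is the same compound as 13.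
- Merits: it mirrors the biosynthesis. Both migrating rings are para-oxygenated and migrate well. Chalcone and flavanone chemistry is dependable C–C bond formation. It ends in the same last step as the chosen route.
- Weak points: the building blocks of A5 must already carry the O1 oxygen beside chlorine and beside the aryloxy group, so the central positional problem is moved into the starting materials (regioselective halogenation or selective demethylation of phloroglucinol-derived ketones). Thallium is toxic and stoichiometric, and with the iodine reagent dehydrogenation to the flavone competes. Because the rearrangement must occur twice, every partial failure gives flavone/isoflavone hybrids of identical mass. Closure of 2'-hydroxy-6'-methoxychalcones to flavanones is an unfavourable equilibrium. Two stereocentres are made only to be destroyed.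
- Comparison: this road is better precedented for single isoflavones and equal in its end game. The chosen plan sets against it a catalytic metal, roughly half the step count, and an O1 position decided by the substrate in the key step rather than beforehand.

**Alternative 3:** The cut is the C3–C4 bond of both units. In the forward key step BF3·OEt2 opens both epoxides of the bis(chalcone epoxide) A7 at their benzylic carbons, each aroyl group shifts to that carbon, and the former α-carbon is left as a formyl group. This gives the bis(α-formyl deoxybenzoin) A6, held as the chelated enol.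
- Merits: C2 is already attached as the formyl carbon, so after unmasking O1 the pyranone closes by dehydration alone. No transition metal is needed. The aroyl shift is established for chalcone epoxides with a 2'-benzyloxy group and a para-alkoxy ring B.
- Weak points: A7 needs benzyl-protected O1 oxygens already in place beside chlorine and the aryloxy group, the same starting-material problem as in Alternative 2. Removing the benzyl groups by hydrogenolysis endangers the C–Cl bond, and removing them with BCl3 would also cleave the C5 methyl ethers and so destroy the lock that makes closure one-directional. β-Ketoaldehydes deformylate easily. Four stereocentres are built and discarded.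
- Comparison: this road is equal or better in carrying C2 with it and in avoiding a C–H oxidation. The chosen plan sets against it the absence of any conflict between benzyl ether and aryl chloride, a shorter sequence, and ring A ketones that need no prior oxygenation.

Key step: step 5

Remark on the chemistry: 14 has no stereocentre; the only stereo-element in the route is the C=C geometry of the transient enaminone 12, drawn E,E, which has no bearing on the outcome.

## Route

Step 1
Reactants: 1 2,4-dimethoxyphenol; 2 methyl 2-(4-bromophenyl)acetate
Product: 3 methyl 2-[4-(2,4-dimethoxyphenoxy)phenyl]acetate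
Conditions: CuI (10 mol%), picolinic acid (20 mol%), K3PO4, DMSO, 90 °C
Reagents that add atoms: none
Why: Ullmann-type copper-catalysed O-arylation of a phenol with an aryl bromide; the electron-rich phenoxide with one ortho substituent is a good partner, and the non-conjugated ester is tolerated by phosphate in dry DMSO.

Step 2
Reactants: 3 methyl 2-[4-(2,4-dimethoxyphenoxy)phenyl]acetate; 4 2-(4-methoxyphenyl)acetyl chloride
Product: 5 methyl 2-[4-[2,4-dimethoxy-5-[2-(4-methoxyphenyl)acetyl]phenoxy]phenyl]acetate
Conditions: SnCl4, CH2Cl2, −20 → 0 °C
Reagents that add atoms: none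
Why: Friedel–Crafts acylation; C5 of the trioxygenated ring is para to one methoxy group and ortho to the other, whereas the site between the methoxy groups is shielded and C6 is meta to both, so one ketone isomer is expected; SnCl4 at low temperature avoids chelation-assisted loss of the methyl ether ortho to the new ketone.

Step 3
Reactants: 5 methyl 2-[4-[2,4-dimethoxy-5-[2-(4-methoxyphenyl)acetyl]phenoxy]phenyl]acetate
Product: 6 2-[4-[2,4-dimethoxy-5-[2-(4-methoxyphenyl)acetyl]phenoxy]phenyl]acetic acid
Conditions: LiOH·H2O, THF/MeOH/H2O, rt, argon; then 1 M HCl
Reagents that add atoms: lithium hydroxide, [Li+].[OH-]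
Why: Ester saponification by acyl substitution; ketone and aryl ethers are inert, and exclusion of air prevents autoxidation of the deoxybenzoin enolate.

Step 4
Reactants: 6 2-[4-[2,4-dimethoxy-5-[2-(4-methoxyphenyl)acetyl]phenoxy]phenyl]acetic acid; 7 1-chloro-2,4-dimethoxybenzene
Product: 9 bis-deoxybenzoin 1-(5-chloro-2,4-dimethoxyphenyl)-2-[4-[2,4-dimethoxy-5-[2-(4-methoxyphenyl)acetyl]phenoxy]phenyl]ethan-1-one, via acid chloride 8 (not isolated)
Conditions: (COCl)2, cat. DMF, CH2Cl2, 0 °C → rt, evaporate; then 7 (3 equiv), SnCl4, CH2Cl2, 0 °C → rt
Reagents that add atoms: none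
Why: Acid chloride formation followed by Friedel–Crafts acylation; in 7 the carbon para to the 2-methoxy and ortho to the 4-methoxy group (meta to Cl) is the only strongly activated open site, and every ring of 8 is either acyl-deactivated or mono-oxygenated, so the excess of 7 should outrun self-acylation.

Step 5
Reactants: 9 bis-deoxybenzoin 1-(5-chloro-2,4-dimethoxyphenyl)-2-[4-[2,4-dimethoxy-5-[2-(4-methoxyphenyl)acetyl]phenoxy]phenyl]ethan-1-one
Product: 11 bis(2-hydroxydeoxybenzoin) 1-(3-chloro-2-hydroxy-4,6-dimethoxyphenyl)-2-[4-[2-hydroxy-4,6-dimethoxy-3-[2-(4-methoxyphenyl)acetyl]phenoxy]phenyl]ethan-1-one, via bis(trifluoroacetate) 10 (not isolated)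
Conditions: Pd(OAc)2 (20 mol%), K2S2O8 (5 equiv), CF3CO2H/(CF3CO)2O 9:1, 50 °C; then H2O, NaHCO3, THF, rt
Reagents that add atoms: trifluoroacetic acid, OC(=O)C(F)(F)F
Why: In CF3CO2H the acetate ligands are exchanged for trifluoroacetate, and the electrophilic divalent palladium binds each ketone oxygen, which is electron-rich here (ortho and para methoxy groups) and turned toward the ring hydrogen because the other ortho position carries a methoxy group. Concerted metalation–deprotonation at that single ortho C–H, which is acidified by the neighbouring Cl or aryloxy oxygen, gives a five-membered palladacycle; persulfate oxidises it to tetravalent palladium, and C–O reductive elimination releases the aryl trifluoroacetate and divalent palladium. The closest known reaction type is the palladium-catalysed, carbonyl-directed ortho C–H hydroxylation of aryl ketones with persulfate or PhI(O2CCF3)2 in CF3CO2H/(CF3CO)2O, applied here twice in one molecule. Two C–O bonds form (C8a–O1 of both units), no ring closes and no stereocentre arises. The selectivity needed is one of site: against the other lone-pair direction of each ketone, which could reach the benzyl ring only through a six-membered palladacycle, against undirected palladation of the anisole and phenoxy rings, and against the benzylic methylenes. It is secured by the chelate and by the fact that each aroyl ring offers exactly one ortho C–H, a carbon meta to both methoxy groups that an undirected electrophile would choose last. The anhydride keeps the new oxygens as trifluoroacetates in 10, which neither bind the catalyst nor are oxidised further, and mild aqueous base then frees the hydrogen-bonded phenols of 11.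

Step 6
Reactants: 11 bis(2-hydroxydeoxybenzoin) 1-(3-chloro-2-hydroxy-4,6-dimethoxyphenyl)-2-[4-[2-hydroxy-4,6-dimethoxy-3-[2-(4-methoxyphenyl)acetyl]phenoxy]phenyl]ethan-1-one
Product: 13 pentamethyl ether 8-chloro-3-[4-[[5,7-dimethoxy-3-(4-methoxyphenyl)-4-oxo-4H-chromen-8-yl]oxy]phenyl]-5,7-dimethoxy-4H-chromen-4-one, via bis-enaminone 12 (not isolated)
Conditions: Me2NCH(OMe)2 (6 equiv), DMF, 90 °C
Reagents that add atoms: N,N-dimethylformamide dimethyl acetal, COC(OC)N(C)C
Why: Amide-acetal condensation at each activated methylene gives the enaminone, and the ortho phenol adds to its β-carbon with loss of dimethylamine (the standard deoxybenzoin-to-isoflavone closure); only the oxygen installed in step 5 is free, so each pyranone can close in one direction only.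

Step 7
Reactants: 13 pentamethyl ether 8-chloro-3-[4-[[5,7-dimethoxy-3-(4-methoxyphenyl)-4-oxo-4H-chromen-8-yl]oxy]phenyl]-5,7-dimethoxy-4H-chromen-4-one
Product: 14 bisoflavolin I, 8-chloro-3-[4-[[5,7-dihydroxy-3-(4-hydroxyphenyl)-4-oxo-4H-chromen-8-yl]oxy]phenyl]-5,7-dihydroxy-4H-chromen-4-one
Conditions: BBr3 (15 equiv), CH2Cl2, −78 °C → rt; then ice-water
Reagents that add atoms: none
Why: Lewis-acid ether cleavage: BBr3 binds each methoxy oxygen and bromide attacks the methyl carbon (SN2); the diaryl ether and the aryl chloride have no sp3 carbon and persist, and the pyranones stay closed in the anhydrous medium, so 8- and 6-substitution cannot scramble.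

## Compound list

1 | 2,4-dimethoxyphenol | COc1ccc(O)c(OC)c1 | starting material
2 | methyl 2-(4-bromophenyl)acetate | COC(=O)Cc1ccc(Br)cc1 | starting material
3 | methyl 2-[4-(2,4-dimethoxyphenoxy)phenyl]acetate | COC(=O)Cc1ccc(Oc2ccc(OC)cc2OC)cc1 | intermediate
4 | 2-(4-methoxyphenyl)acetyl chloride | COc1ccc(CC(Cl)=O)cc1 | starting material
5 | methyl 2-[4-[2,4-dimethoxy-5-[2-(4-methoxyphenyl)acetyl]phenoxy]phenyl]acetate | COC(=O)Cc1ccc(Oc2cc(C(=O)Cc3ccc(OC)cc3)c(OC)cc2OC)cc1 | intermediate
6 | 2-[4-[2,4-dimethoxy-5-[2-(4-methoxyphenyl)acetyl]phenoxy]phenyl]acetic acid | OC(=O)Cc1ccc(Oc2cc(C(=O)Cc3ccc(OC)cc3)c(OC)cc2OC)cc1 | intermediate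
7 | 1-chloro-2,4-dimethoxybenzene | COc1ccc(Cl)c(OC)c1 | starting material
8 | 2-[4-[2,4-dimethoxy-5-[2-(4-methoxyphenyl)acetyl]phenoxy]phenyl]acetyl chloride (not isolated) | ClC(=O)Cc1ccc(Oc2cc(C(=O)Cc3ccc(OC)cc3)c(OC)cc2OC)cc1 | intermediate
9 | bis-deoxybenzoin, 1-(5-chloro-2,4-dimethoxyphenyl)-2-[4-[2,4-dimethoxy-5-[2-(4-methoxyphenyl)acetyl]phenoxy]phenyl]ethan-1-one | COc1cc(OC)c(Cl)cc1C(=O)Cc1ccc(Oc2cc(C(=O)Cc3ccc(OC)cc3)c(OC)cc2OC)cc1 | intermediate
10 | bis(trifluoroacetate) of 11, both new phenolic oxygens as O–C(O)CF3 esters (not isolated) | COc1cc(OC)c(Cl)c(OC(=O)C(F)(F)F)c1C(=O)Cc1ccc(Oc2c(OC(=O)C(F)(F)F)c(C(=O)Cc3ccc(OC)cc3)c(OC)cc2OC)cc1 | intermediate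
11 | bis(2-hydroxydeoxybenzoin), 1-(3-chloro-2-hydroxy-4,6-dimethoxyphenyl)-2-[4-[2-hydroxy-4,6-dimethoxy-3-[2-(4-methoxyphenyl)acetyl]phenoxy]phenyl]ethan-1-one | COc1cc(OC)c(Cl)c(O)c1C(=O)Cc1ccc(Oc2c(O)c(C(=O)Cc3ccc(OC)cc3)c(OC)cc2OC)cc1 | intermediate
12 | bis-enaminone, the 3-(dimethylamino)methylene derivative of 11 at both CH2 groups, drawn E,E (not isolated) | COc1cc(OC)c(Cl)c(O)c1C(=O)/C(=C/N(C)C)c1ccc(Oc2c(O)c(C(=O)/C(=C/N(C)C)c3ccc(OC)cc3)c(OC)cc2OC)cc1 | intermediate
13 | 8-chloro-3-[4-[[5,7-dimethoxy-3-(4-methoxyphenyl)-4-oxo-4H-chromen-8-yl]oxy]phenyl]-5,7-dimethoxy-4H-chromen-4-one | O=c1c(-c2ccc(Oc3c(OC)cc(OC)c4c(=O)c(-c5ccc(OC)cc5)coc34)cc2)coc2c(Cl)c(OC)cc(OC)c12 | intermediate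
14 | bisoflavolin I, 8-chloro-3-[4-[[5,7-dihydroxy-3-(4-hydroxyphenyl)-4-oxo-4H-chromen-8-yl]oxy]phenyl]-5,7-dihydroxy-4H-chromen-4-one | O=c1c(-c2ccc(Oc3c(O)cc(O)c4c(=O)c(-c5ccc(O)cc5)coc34)cc2)coc2c(Cl)c(O)cc(O)c12 | target

## Step count and risks

Total: 7 steps. Longest linear sequence: 7 steps (1 and 2 to 14).

**Step 5 (key step).** The chelate-directed palladation at C–H bonds flanked by Cl or by the aryloxy group may be slow. Three processes can then take over:
- oxidation outside the chelate, that is, undirected palladation or one-electron oxidation of the methoxy-bearing spectator rings and oxidation at the two ArCH2C(=O) methylenes by persulfate in CF3CO2H;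
- in unit 2, attack of the arylpalladium, which sits ortho to the ether oxygen, on ring B (oxidative closure to a dibenzofuran) instead of C–O reductive elimination;
- stalling after the first oxygenation.

The fallback gives up the C–H oxidation and brings both O1 oxygens in as methyl ethers, to be freed by chelation-controlled demethylation. It sets out from 2 and comes back to the route at 11. Coupling of 2 with commercial 2,4,6-trimethoxyphenol under the conditions of step 1 should give methyl 2-[4-(2,4,6-trimethoxyphenoxy)phenyl]acetate F1. Acylation with 4 (SnCl4) at either of its two equivalent open positions should give methyl 2-[4-[2,4,6-trimethoxy-3-[2-(4-methoxyphenyl)acetyl]phenoxy]phenyl]acetate F2, and saponification the acid 2-[4-[2,4,6-trimethoxy-3-[2-(4-methoxyphenyl)acetyl]phenoxy]phenyl]acetic acid F3. Its acid chloride 2-[4-[2,4,6-trimethoxy-3-[2-(4-methoxyphenyl)acetyl]phenoxy]phenyl]acetyl chloride F4 would acylate commercial 2-chloro-1,3,5-trimethoxybenzene to the heptamethoxy bis-ketone 1-(3-chloro-2,4,6-trimethoxyphenyl)-2-[4-[2,4,6-trimethoxy-3-[2-(4-methoxyphenyl)acetyl]phenoxy]phenyl]ethan-1-one F5. BCl3 (CH2Cl2, −78 → 0 °C) should then remove one ortho methyl ether at each ketone and give 11. The price is that each ketone of F5 has two ortho methoxy groups. The one wedged between the carbonyl and Cl (or the aryloxy group) is twisted out of conjugation and should go first, but this is a preference of degree, whereas the main route has a single C–H to choose.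

**Step 4.** Acylation of the chlorine-deactivated arene 7 may be sluggish with SnCl4. Forcing it with a stronger Lewis acid or longer times invites chelation-assisted loss of the methyl ethers ortho to the ketones, which would open a second closure site in step 6. Self-acylation of 8 at its anisole ring is a lesser concern. The fallback replaces electrophilic substitution by a Negishi acylation; it sets out from 7 and comes back at 9. Iodination of 7 (N-iodosuccinimide, cat. CF3CO2H, MeCN) para to the 2-methoxy group should give 1-chloro-5-iodo-2,4-dimethoxybenzene F6. Zinc insertion (Zn dust, LiCl, THF, 50 °C) gives (5-chloro-2,4-dimethoxyphenyl)zinc iodide F7. Pd(PPh3)4 (zerovalent palladium, THF, rt) couples F7 with acid chloride 8, prepared as in the first half of step 4, to 9. The ketone position is then fixed by the former C–I bond and no Lewis acid is present.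

**Step 1.** Under hot phosphate in DMSO the methyl arylacetate may be hydrolysed or condensed at its acidic CH2, and the electron-rich phenol 1 may be oxidised by copper and traces of air before it couples. The fallback is an uncatalysed SNAr followed by a Willgerodt–Kindler homologation; it sets out from 1 and comes back at 3. 1 and 4-fluoroacetophenone (K2CO3, DMF, 120 °C) should give 1-[4-(2,4-dimethoxyphenoxy)phenyl]ethan-1-one F8. Sulfur and morpholine (S8, 130 °C) convert it into 2-[4-(2,4-dimethoxyphenoxy)phenyl]-1-(morpholin-4-yl)ethane-1-thione F9. Hydrolysis (KOH, aq. EtOH, reflux) gives 2-[4-(2,4-dimethoxyphenoxy)phenyl]acetic acid F10, and Fischer esterification (MeOH, H2SO4) gives 3.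

**Step 6.** The acetal may transfer a methyl group to the two acidic, chelated phenols instead of condensing at the methylenes. Reaction at only one of the two sites would give mixtures of open and closed units. The fallback is a Lewis-acid, Vilsmeier-type closure; it sets out from 11 and comes back at 13. BF3·OEt2 in DMF first ties up each hydroxy ketone as the bis(difluoroboron) chelate of 11 F11, which protects the phenolic oxygens and acidifies the methylenes. MeSO2Cl then generates the chloroiminium ion from DMF, which formylates both methylenes, and aqueous work-up closes both pyranones to 13.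

## Further compounds

F1 | step 5 | methyl 2-[4-(2,4,6-trimethoxyphenoxy)phenyl]acetate | COC(=O)Cc1ccc(Oc2c(OC)cc(OC)cc2OC)cc1
F2 | step 5 | methyl 2-[4-[2,4,6-trimethoxy-3-[2-(4-methoxyphenyl)acetyl]phenoxy]phenyl]acetate | COC(=O)Cc1ccc(Oc2c(OC)cc(OC)c(C(=O)Cc3ccc(OC)cc3)c2OC)cc1
F3 | step 5 | 2-[4-[2,4,6-trimethoxy-3-[2-(4-methoxyphenyl)acetyl]phenoxy]phenyl]acetic acid | OC(=O)Cc1ccc(Oc2c(OC)cc(OC)c(C(=O)Cc3ccc(OC)cc3)c2OC)cc1
F4 | step 5 | 2-[4-[2,4,6-trimethoxy-3-[2-(4-methoxyphenyl)acetyl]phenoxy]phenyl]acetyl chloride | ClC(=O)Cc1ccc(Oc2c(OC)cc(OC)c(C(=O)Cc3ccc(OC)cc3)c2OC)cc1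
F5 | step 5 | 1-(3-chloro-2,4,6-trimethoxyphenyl)-2-[4-[2,4,6-trimethoxy-3-[2-(4-methoxyphenyl)acetyl]phenoxy]phenyl]ethan-1-one | COc1cc(OC)c(Cl)c(OC)c1C(=O)Cc1ccc(Oc2c(OC)cc(OC)c(C(=O)Cc3ccc(OC)cc3)c2OC)cc1
F6 | step 4 | 1-chloro-5-iodo-2,4-dimethoxybenzene | COc1cc(OC)c(I)cc1Cl
F7 | step 4 | (5-chloro-2,4-dimethoxyphenyl)zinc iodide | COc1cc(OC)c([Zn]I)cc1Cl
F8 | step 1 | 1-[4-(2,4-dimethoxyphenoxy)phenyl]ethan-1-one | CC(=O)c1ccc(Oc2ccc(OC)cc2OC)cc1
F9 | step 1 | 2-[4-(2,4-dimethoxyphenoxy)phenyl]-1-(morpholin-4-yl)ethane-1-thione | S=C(Cc1ccc(Oc2ccc(OC)cc2OC)cc1)N1CCOCC1
F10 | step 1 | 2-[4-(2,4-dimethoxyphenoxy)phenyl]acetic acid | OC(=O)Cc1ccc(Oc2ccc(OC)cc2OC)cc1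
F11 | step 6 | bis(difluoroboron) chelate of 11, each 2-hydroxyaryl ketone as its six-membered O,O-BF2 chelate | F[B-]1(F)Oc2c(Cl)c(OC)cc(OC)c2C(Cc2ccc(Oc3c(OC)cc(OC)c4c3O[B-](F)(F)[O+]=C4Cc3ccc(OC)cc3)cc2)=[O+]1
A1 | alternative 1 | methyl 4-(2-benzyloxy-4,6-dimethoxyphenoxy)benzoate | COC(=O)c1ccc(Oc2c(OC)cc(OC)cc2OCc2ccccc2)cc1
A2 | alternative 1 | 1-benzyloxy-2-ethynyloxy-3,5-dimethoxybenzene | C#COc1c(OC)cc(OC)cc1OCc1ccccc1
A3 | alternative 1 | methyl coumalate, methyl 2-oxo-2H-pyran-5-carboxylate | COC(=O)c1ccc(=O)oc1
A4 | alternative 2 | pentamethyl ether of the target, identical with 13 | O=c1c(-c2ccc(Oc3c(OC)cc(OC)c4c(=O)c(-c5ccc(OC)cc5)coc34)cc2)coc2c(Cl)c(OC)cc(OC)c12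
A5 | alternative 2 | bis-flavanone, 8-chloro-2-[4-[[5,7-dimethoxy-2-(4-methoxyphenyl)-4-oxochroman-8-yl]oxy]phenyl]-5,7-dimethoxychroman-4-one, mixture of diastereomers with both C2 centres undefined | O=C1CC(c2ccc(Oc3c(OC)cc(OC)c4C(=O)CC(c5ccc(OC)cc5)Oc34)cc2)Oc2c(Cl)c(OC)cc(OC)c12
A6 | alternative 3 | bis(α-formyl deoxybenzoin) with benzyl ethers at both future O1 oxygens, chelated Z,Z-enol form | COc1cc(OC)c(Cl)c(OCc2ccccc2)c1C(=O)/C(=C\O)c3ccc(Oc4c(OC)cc(OC)c(C(=O)/C(=C\O)c5ccc(OC)cc5)c4OCc6ccccc6)cc3
A7 | alternative 3 | bis(chalcone epoxide) with benzyl ethers at both future O1 oxygens, each epoxide trans, drawn as one diastereomer of the racemate | COc1cc(OC)c(Cl)c(OCc2ccccc2)c1C(=O)[C@@H]1O[C@H]1c1ccc(Oc2c(OC)cc(OC)c(C(=O)[C@@H]3O[C@H]3c3ccc(OC)cc3)c2OCc2ccccc2)cc1
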